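The earlier runs and the new flask were computed with constants of no real substance, and the scatter is random.

The autumn and dusk flasks share one temperature, one catalyst charge of 0.00500 M and 1.00 M of starting material, and dusk has half the reagent. The time a flask takes to make a fixed amount of product plays the part of a time constant, so comparing such times compares mean rates.

| flask | starting material | reagent | free catalyst | product | time |
|---|---|---|---|---|---|
| autumn | 1.00 M | 1.10 M | 0.00500 M |  |  |
| summer | 0.600 M | 0.700 M | 0.00500 M |  |  |
| midnight | 0.500 M | 1.10 M | 0.00500 M |  |  |
| dusk | 1.00 M | 0.550 M | 0.00500 M |  |  |
| noon | 1.00 M | 1.10 M | 0.00500 M | 0.300 M | 35 min |

| autumn run: time / min | autumn run: [product] / M | summer run: time / min | summer run: [product] / M | midnight run: time / min | midnight run: [product] / M | dusk run: time / min | dusk run: [product] / M |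
|---|---|---|---|---|---|---|---|
| 1.6 | 0.017 | 1.6 | 0.008 | 1.6 | 0.029 | 1.6 | 0.016 |
| 4.7 | 0.076 | 4.7 | 0.038 | 4.7 | 0.040 | 4.7 | 0.047 |
| 9.0 | 0.138 | 9.0 | 0.084 | 9.0 | 0.077 | 9.0 | 0.093 |
| 14 | 0.210 | 14 | 0.120 | 14 | 0.130 | 14 | 0.127 |
| 20 | 0.287 | 20 | 0.147 | 20 | 0.168 | 20 | 0.171 |
| 27 | 0.364 | 27 | 0.174 | 27 | 0.214 | 27 | 0.209 |
| 35 | 0.434 | 35 | 0.207 | 35 | 0.250 | 35 | 0.244 |

(standard deviation of a reading: 0.008 M)

- Overall: starting material + reagent -> product, with free catalyst as catalyst.
- Constant volume, constant temperature.
- Readings of a species count what is bound in complexes too.
- An order is taken over about fifteen percent of the charge, up and down.
- A share of product counts the product that was charged too.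

- apparent order in [reagent] of the starting rate, round the charge of the autumn run (the rate where two percent of its starting material have turned into product)
- apparent order in [starting material] of the starting rate, round the charge of the autumn run (the rate where two percent of its starting material have turned into product) (one fixed amount of product, the same in the runs compared)
- the summer run starts with 0.400 M less of starting material and of reagent than the autumn run, and with no product. Compared where both hold the same amount of starting material, once fifteen percent of what the summer run was charged with has turned into product, is the summer run faster, slower or alike (within a tenth)?
- product in the noon run at 35 min, as a share of the starting material charged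
- which of these the readings show (nothing beyond the main steps / a little impurity takes part of the catalyst at once / the product kills the catalyst / the two partners rest in a complex / the substrate ties up the catalyst)

The first way compares the two flasks at one moment. At 14 min the autumn flask holds 0.210 M of product and the dusk flask 0.127 M, a ratio of 0.605. Read against the halved reagent, that ratio gives an order in reagent of 0.726, and the scatter of the dusk reading alone moves this by 0.0909. But the comparison drifts: at that moment the dusk flask still holds 0.873 M of starting material, more than the 0.790 M in the autumn flask, so the two flasks then differ in more than reagent.

The second way compares the flasks at one amount of product. The autumn flask reaches 0.210 M at 14 min and the dusk flask 0.209 M at 27 min, so both have spent nearly the same starting material. Over that span the mean reagent is 0.446 M in dusk, where reagent is the limiting reagent, and 0.995 M in autumn. The logarithm of the time ratio over the logarithm of the mean-reagent ratio gives 0.817. This number is the equal-product order: the logarithm of the ratio of the times two flasks need for one amount of product, divided by the logarithm of the ratio of the mean amounts of the species that differs.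

The two ways part by 0.0910, about the shift that the scatter of the one dusk reading gives, so the readings do not firmly separate them. The first way still sets unlike amounts of starting material side by side, and the second way does not, so my own reckoning stands near 0.817, with one caution: this value spans a halving of reagent, not the narrow band round the autumn charge that is asked.

The forecast, made from the same runs, gave 0.6 in reagent, 0.75 in starting material, alike for the summer run, 73% for noon and "nothing beyond the main steps", holding that “Both orders fit the plain cycle”. Its reagent order is lower than mine.

The flask ran by these steps:

    2 free catalyst ⇌ catalyst dimer, settled at all times (6680 L mol⁻¹)
    catalyst dimer + starting material + reagent → product + catalyst dimer (18.12 L² mol⁻² min⁻¹)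
    starting material + reagent ⇌ idle substrate-reagent adduct, settled at all times (0.8010 L mol⁻¹)

The simulation gives orders of 0.73 in reagent and 0.78 in starting material, alike for the summer run at a ratio of 1.0, 73.5% for noon, and "the two partners rest in a complex". At the start of the autumn run 0.369 M of starting material sat with reagent as idle substrate-reagent adduct, while the catalyst dimer carried the step to product. Across the halved reagent of the dusk run, the rate ratio 0.57 to the autumn run is an order of 0.820, beside 0.817 and above the 0.73 round the charge. In the midnight run, 0.214 M of product stood at 27 min, an equal-product order in starting material of 0.798, against the 0.78 round the autumn charge.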